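The C1 carboxyl and the C5≡C6 alkyne are traced back to a 2,3-epoxycyclohexanone, which is cut open by an Eschenmoser–Tanabe fragmentation.

With the chain numbered C1 (carboxyl carbon) to C19 (the CH2 on furan C2'), the C1 carbonyl and the C5≡C6 triple bond are bridged by C2–C4, so C1–C6 are folded back into a six-membered carbocycle. The precursor is a racemic cis-2,3-epoxycyclohexanone in which the ketone carbon is C5, the quaternary epoxide carbon is C6 (carrying C7–C19 and the furan ring) and the epoxide CH is C1. Its tosylhydrazone fragments in one operation (Eschenmoser–Tanabe): the C1–C6 ring bond is cut, both π bonds of C5≡C6 form and C1 emerges as the aldehyde, the alkyne position being dictated by the ring. A B-alkyl Suzuki coupling and a nucleophilic epoxidation build the precursor; silver(I) oxide gives the acid.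

Key step: step 7

Remark: the target has no stereocentre and no stereogenic double bond, so the given structure is achiral and needs no enantioselective step; the only stereocentres in the route (the epoxide carbons of 11) are made as a racemate and erased in step 7.

Step 1
Reactants: 1 12-bromododecan-1-ol
Product: 2 12-bromododecanal
Conditions: PhI(OAc)2 (1.1 equiv), TEMPO (10 mol%), CH2Cl2, rt
Reagents that add atoms: none
Why: The oxoammonium-mediated (TEMPO/hypervalent iodine) oxidation of a primary alcohol stops at the aldehyde and leaves the primary bromide alone, and removing the hydroxyl at this stage keeps the later organolithium step free of an acidic proton.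

Step 2
Reactants: 2 12-bromododecanal
Product: 3 13-bromotridec-1-ene
Conditions: Ph3PCH3Br (1.3 equiv), KOtBu (1.2 equiv), THF, 0 °C; then 2, 0 °C → rt
Reagents that add atoms: methyltriphenylphosphonium bromide, C[P+](c1ccccc1)(c1ccccc1)c1ccccc1.[Br-]
Why: Wittig methylenation with the unstabilised ylide (base kept below the phosphonium salt so that no free alkoxide remains) should consume the aldehyde far faster than the ylide can be alkylated by the remote primary bromide.

Step 3
Reactants: 4 furan; 3 13-bromotridec-1-ene
Product: 6 2-(tridec-12-en-1-yl)furan, via 2-lithiofuran 5 (not isolated)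
Conditions: furan (2 equiv), n-BuLi (1.2 equiv), THF, −78 → 0 °C; then 3, 0 °C → rt
Reagents that add atoms: none
Why: α-Lithiation of furan (excess furan suppresses 2,5-dilithiation) followed by SN2 alkylation of the furyllithium with an unhindered primary bromide is standard 2-alkylfuran chemistry, and the terminal alkene is inert to it.

Step 4
Reactants: 7 cyclohex-2-en-1-one
Product: 8 2-iodocyclohex-2-en-1-one
Conditions: I2 (1.5 equiv), K2CO3 (1.2 equiv), DMAP (20 mol%), THF/H2O (1:1), rt
Reagents that add atoms: iodine, II
Why: Baylis–Hillman-type α-iodination: DMAP adds in conjugate fashion, the enolate is iodinated at C2 and E1cB loss of the amine restores the enone.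

Step 5
Reactants: 6 2-(tridec-12-en-1-yl)furan; 8 2-iodocyclohex-2-en-1-one
Product: 10 2-[13-(furan-2-yl)tridecyl]cyclohex-2-en-1-one, via 9-[13-(furan-2-yl)tridecyl]-9-BBN 9 (not isolated)
Conditions: 9-BBN (0.5 M in THF, slightly less than 1 equiv relative to 6), THF, 0 °C → rt; then 8, PdCl2(dppf) (5 mol%), AsPh3 (5 mol%), Cs2CO3, DMF/THF/H2O, rt
Reagents that add atoms: none
Why: 9-BBN hydroborates only the terminal alkene, anti-Markovnikov (the aromatic furan does not react), and the primary B-alkyl borane, once activated by base, is transferred to palladium in a B-alkyl Suzuki–Miyaura coupling with the α-iodoenone, with the wide-bite-angle dppf ligand favouring reductive elimination over β-hydride loss.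

Step 6
Reactants: 10 2-[13-(furan-2-yl)tridecyl]cyclohex-2-en-1-one
Product: 11 rac-(1S,6S)-1-[13-(furan-2-yl)tridecyl]-7-oxabicyclo[4.1.0]heptan-2-one (cis-2-[13-(furan-2-yl)tridecyl]-2,3-epoxycyclohexan-1-one)
Conditions: 30% aq. H2O2 (3 equiv), aq. NaOH (0.3 equiv), MeOH/THF, 0 °C → rt
Reagents that add atoms: hydrogen peroxide, OO
Why: Weitz–Scheffer nucleophilic epoxidation, in which hydroperoxide adds to C3 of the enone and the enolate closes onto oxygen, ignores the electron-rich furan; the two new stereocentres form together as the racemate with the cis ring fusion that a cyclohexane-fused oxirane must have, and both are erased in step 7.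

Step 7
Reactants: 11 rac-(1S,6S)-1-[13-(furan-2-yl)tridecyl]-7-oxabicyclo[4.1.0]heptan-2-one; 12 p-toluenesulfonyl hydrazide
Product: 15 19-(furan-2-yl)nonadec-5-ynal, via epoxy tosylhydrazone 13 (not isolated), via hydroxy azoalkene 14 (not isolated)
Conditions: TsNHNH2 (1.0 equiv), CH2Cl2/AcOH (2:1), −20 °C → rt
Reagents that add atoms: none
Why: Acid-catalysed condensation of 12 with the ketone gives the epoxy tosylhydrazone 13, whose N–H nitrogen pushes electrons through the C=N carbon (C5) to open the oxirane at the quaternary carbon C6, giving the hydroxy azoalkene 14; the C1 oxygen then collapses to the carbonyl while the C1–C6 σ bond breaks in a Grob-type fragmentation that completes C5≡C6 and expels N2 and p-toluenesulfinate. The closest known reaction type is this same Eschenmoser–Tanabe fragmentation of 2-alkyl-2,3-epoxycyclohexanone sulfonylhydrazones to alk-5-ynals. No ring is closed (the carbocycle and the oxirane are both opened) and no stereocentre is formed, so the two stereocentres of racemic 11 simply disappear. The selectivity required is positional: the alkyne must sit at C5≡C6, and the ring guarantees this because the hydrazone carbon and its epoxide neighbour are the only atoms that can become the sp carbons. Chemoselectivity rests on exactly one equivalent of 12 at low temperature, so that the liberated aldehyde is not condensed again, and on the weak acid (AcOH), which should neither open the 2-alkylfuran nor hydrate the new internal alkyne.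

Step 8
Reactants: 15 19-(furan-2-yl)nonadec-5-ynal
Product: 16 19-(furan-2-yl)nonadec-5-ynoic acid
Conditions: Ag2O (2 equiv), aq. NaOH, THF/EtOH, rt, dark; then cold 1 M HCl to pH 3–4, 0 °C, immediate extraction
Reagents that add atoms: water/hydroxide, O (source of the new carboxyl oxygen through the aldehyde hydrate; silver(I) oxide, [Ag+].[Ag+].[O-2], is the net oxygen donor of the balanced equation)
Why: Silver(I) oxide in aqueous base (Tollens-type oxidation) takes the aldehyde hydrate to the carboxylate without touching the internal alkyne or the furan, and the brief cold acidification to pH 3–4 should not hydrolyse the furan.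

Compound list
1 | 12-bromododecan-1-ol | OCCCCCCCCCCCCBr | starting material
2 | 12-bromododecanal | O=CCCCCCCCCCCCBr | intermediate
3 | 13-bromotridec-1-ene | C=CCCCCCCCCCCCBr | intermediate
4 | furan | c1ccoc1 | starting material
5 | 2-lithiofuran | [Li]c1ccco1 | intermediate (not isolated)
6 | 2-(tridec-12-en-1-yl)furan [13-(furan-2-yl)tridec-1-ene] | C=CCCCCCCCCCCCc1ccco1 | intermediate
7 | cyclohex-2-en-1-one | O=C1C=CCCC1 | starting material
8 | 2-iodocyclohex-2-en-1-one | O=C1C(I)=CCCC1 | intermediate
9 | 9-[13-(furan-2-yl)tridecyl]-9-borabicyclo[3.3.1]nonane | o1cccc1CCCCCCCCCCCCCB1C2CCCC1CCC2 | intermediate (not isolated)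
10 | 2-[13-(furan-2-yl)tridecyl]cyclohex-2-en-1-one | O=C1CCCC=C1CCCCCCCCCCCCCc1ccco1 | intermediate
11 | rac-(1S,6S)-1-[13-(furan-2-yl)tridecyl]-7-oxabicyclo[4.1.0]heptan-2-one (cis-fused epoxyketone, racemate, (1S,6S) enantiomer drawn) | O=C1CCC[C@@H]2O[C@]12CCCCCCCCCCCCCc1ccco1 | intermediate
12 | p-toluenesulfonyl hydrazide | Cc1ccc(cc1)S(=O)(=O)NN | starting material
13 | p-toluenesulfonylhydrazone of 11 (racemic, cis-fused epoxide retained, C=N geometry undefined) | Cc1ccc(cc1)S(=O)(=O)NN=C1CCC[C@@H]2O[C@]12CCCCCCCCCCCCCc1ccco1 | intermediate (not isolated)
14 | 2-[13-(furan-2-yl)tridecyl]-3-[(4-methylphenyl)sulfonyldiazenyl]cyclohex-2-en-1-ol (racemic, carbinol configuration carried over from 11) | Cc1ccc(cc1)S(=O)(=O)N=NC1=C(CCCCCCCCCCCCCc2ccco2)[C@@H](O)CCC1 | intermediate (not isolated)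
15 | 19-(furan-2-yl)nonadec-5-ynal | O=CCCCC#CCCCCCCCCCCCCCc1ccco1 | intermediate
16 | 19-(furan-2-yl)nonadec-5-ynoic acid (achiral) | O=C(O)CCCC#CCCCCCCCCCCCCCc1ccco1 | target

Total step count: 8. Longest linear sequence: 7 steps (steps 1, 2, 3, 5, 6, 7, 8); step 4 is a one-step side branch.

Steps most likely to fail

Step 7. Hydrazone formation and fragmentation run side by side in the acidic medium, so part of the aldehyde set free can be captured by hydrazide that has not yet reacted, the hydrazone can stall before ring cleavage, and long contact with acid can erode the furan. The fallback keeps the disconnection but changes the mechanism to a neutral thermal one with no free hydrazine present when the aldehyde appears. Setting out from 11, condensation with the known reagent 1-amino-2-phenylaziridine (NN1CC1c1ccccc1) in CH2Cl2 at 0 °C would give the N-(2-phenylaziridin-1-yl)imine of 11 F1 as a mixture of stereoisomers. After a cold aqueous wash to remove excess reagent, F1 is warmed in toluene under neutral conditions until gas evolution stops. Loss of styrene and N2 triggers the same epoxide opening and C1–C6 cleavage (aminoaziridine variant of the epoxyketone–alkynone fragmentation), and the sequence comes back to the route at 15.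

Step 5. Slow boron-to-palladium transfer of the long-chain alkyl group would leave the base-sensitive α-iodoenone exposed to aqueous carbonate, where it can be reduced or degraded, and protodeboronation of the borane can compete. The fallback replaces the boron nucleophile by a zinc one and needs no base. Setting out from 6, hydroboration–oxidation (9-BBN, THF; then NaOH, H2O2) would give 13-(furan-2-yl)tridecan-1-ol F2. Premixed PPh3/I2/imidazole in CH2Cl2 at 0 °C converts it to 2-(13-iodotridecyl)furan F3. Zinc insertion (Zn dust, LiCl, THF) gives [13-(furan-2-yl)tridecyl]zinc iodide F4. Negishi coupling of F4 with 8 (Pd2(dba)3, tri(2-furyl)phosphine, THF/DMF, rt) comes back to the route at 10.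

Step 3. The basic furyllithium can remove HBr from the long-chain bromide instead of substituting it, alkylation can stop short of completion in THF, and a second lithiation–alkylation at furan C5 can give dialkylated material. The fallback reverses the polarity of the bond formation. Setting out from 3, magnesium in THF would give tridec-12-en-1-ylmagnesium bromide F5. Nickel-catalysed Kumada–Corriu coupling of F5 with commercial 2-bromofuran (Brc1ccco1; NiCl2(dppp) 2 mol%, THF/Et2O, 0 °C → rt) comes back to the route at 6.

Further compounds
F1 | step 7 | N-(2-phenylaziridin-1-yl)imine of 11 (racemic cis-epoxide, aziridine carbon and C=N geometry undefined) | C1(CCC[C@@H]2O[C@]12CCCCCCCCCCCCCc1ccco1)=NN1CC1c1ccccc1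
F2 | step 5 | 13-(furan-2-yl)tridecan-1-ol | OCCCCCCCCCCCCCc1ccco1
F3 | step 5 | 2-(13-iodotridecyl)furan | ICCCCCCCCCCCCCc1ccco1
F4 | step 5 | [13-(furan-2-yl)tridecyl]zinc iodide | I[Zn]CCCCCCCCCCCCCc1ccco1
F5 | step 3 | tridec-12-en-1-ylmagnesium bromide | Br[Mg]CCCCCCCCCCCC=C
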